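The route rests on cutting the C2–C3 bond of the dihydrofuran ring. Both carbons are natively electrophilic, C3 as an aryl aldehyde carbon and C2 as the β-carbon of an acrylate hung on the phenol oxygen O1. The feature exploited is this vicinal O-bearing C2/C3 pair next to the benzene ring. One-electron reduction turns C3 into a nucleophilic ketyl, which in one operation closes the O1–C2–C3–C3a–C7a ring, forms C2–C3 and sets both ring stereocentres trans. The CH2CO2Me arm left on C2 becomes the acrolein by reduction and one formaldehyde unit. The precursor is a flat salicylaldehyde (E)-aryloxyacrylate whose only stereocentre is the silyl-protected C1′ carbinol on C5.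

Key step: step 7

Stereochemical reading of the target: C2 is R, C3 is S, their substituents are trans on the dihydrofuran ring, and the side-chain carbinol carbon C1′ is R.

The sense of induction of the aminodiol ligand on an aryl aldehyde ketyl is not assigned in advance; either enantiomer of the ligand is made the same way from the corresponding styrene oxide.

Step 1
Reactants: 1 4-hydroxyacetophenone
Product: 2 4-(tert-butyldimethylsilyloxy)acetophenone
Conditions: t-BuMe2SiCl (1.1 equiv), imidazole (2 equiv), DMF, rt
Reagents that add atoms: tert-butyldimethylsilyl chloride, CC(C)(C)[Si](C)(C)Cl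
Why: Imidazole-promoted O-silylation masks the acidic phenol, so the ketone is not deactivated as a phenoxide in the reduction, and no free p-hydroxybenzylic carbinol, which could racemise through a p-quinone methide, is ever formed.

Step 2
Reactants: 2 4-(tert-butyldimethylsilyloxy)acetophenone
Product: 3 (1R)-1-[4-(tert-butyldimethylsilyloxy)phenyl]ethanol
Conditions: RuCl[(R,R)-TsDPEN](p-cymene) (1 mol %), HCO2H–Et3N (5:2), 40 °C
Reagents that add atoms: none
Why: In the Noyori asymmetric transfer hydrogenation the (R,R)-TsDPEN ruthenium hydride reduces aryl methyl ketones to (R)-1-arylethanols, which sets C1′; the irreversible formic acid donor guards against erosion with this electron-rich arene, and the aryl silyl ether tolerates the mildly acidic medium.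

Step 3
Reactants: 3 (1R)-1-[4-(tert-butyldimethylsilyloxy)phenyl]ethanol
Product: 5 4-[(1R)-1-(tert-butyldimethylsilyloxy)ethyl]phenol, via bis-silyl ether 4 (not isolated)
Conditions: t-BuMe2SiCl (1.2 equiv), imidazole (2 equiv), DMF, rt; aqueous wash; crude 4, Cs2CO3 (0.5 equiv), DMF–H2O (10:1), rt
Reagents that add atoms: tert-butyldimethylsilyl chloride, CC(C)(C)[Si](C)(C)Cl
Why: Routine silylation of the carbinol is followed by carbonate-mediated hydrolysis, which cleaves aryl silyl ethers (phenoxide leaving group) far faster than alkyl ones, and the basic room-temperature medium avoids ionisation at C1′.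

Step 4
Reactants: 5 4-[(1R)-1-(tert-butyldimethylsilyloxy)ethyl]phenol; 6 formaldehyde (as paraformaldehyde)
Product: 8 5-[(1R)-1-(tert-butyldimethylsilyloxy)ethyl]-2-hydroxybenzaldehyde, via hydroxymethylphenol 7 (not isolated)
Conditions: MgCl2 (2 equiv), Et3N (4 equiv), (CH2O)n (6 equiv), THF, reflux; cold aq. citric acid
Reagents that add atoms: formaldehyde 6, C=O
Why: In the Casnati–Skattebøl ortho-formylation the magnesium phenoxide steers formaldehyde to the ortho carbon (both ortho sites are equivalent, para is blocked) to give 7, which a second formaldehyde oxidises by Oppenauer-type hydride transfer; the silanolate on C1′ is too poor a nucleofuge to leave from the phenoxide, so C1′ should hold.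

Step 5
Reactants: 8 5-[(1R)-1-(tert-butyldimethylsilyloxy)ethyl]-2-hydroxybenzaldehyde; 9 methyl propiolate
Product: 10 methyl (E)-3-[2-formyl-4-[(1R)-1-(tert-butyldimethylsilyloxy)ethyl]phenoxy]acrylate
Conditions: methyl propiolate (1.1 equiv), N-methylmorpholine (20 mol %), CH2Cl2, 0 °C to rt
Reagents that add atoms: methyl propiolate 9, C#CC(=O)OC
Why: The tertiary-amine-catalysed oxa-Michael addition of a phenol to an ynoate runs through the β-ammonium acrylate by addition–elimination and should give the (E)-aryloxyacrylate, the acidic phenol supplying the proton before any attack on the ortho aldehyde.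

Step 6
Reactants: 11 benzylamine; 12 styrene oxide (2 equiv, one enantiomer)
Product: 13 2,2′-(benzylazanediyl)bis(1-phenylethanol) (C2-symmetric)
Conditions: MeOH, reflux; crystallisation
Reagents that add atoms: styrene oxide 12, C1OC1c1ccccc1
Why: Twofold SN2 aminolysis at the unsubstituted epoxide carbon leaves the benzylic stereocentres untouched and gives a C2-symmetric tridentate aminodiol, a ligand type known to bind samarium.

Step 7
Reactants: 10 methyl (E)-3-[2-formyl-4-[(1R)-1-(tert-butyldimethylsilyloxy)ethyl]phenoxy]acrylate
Product: 16 methyl 2-[(2R,3S)-5-[(1R)-1-(tert-butyldimethylsilyloxy)ethyl]-3-hydroxy-2,3-dihydro-1-benzofuran-2-yl]acetate, via samarium ketyl 14 (not isolated), via samarium enolate 15 (not isolated)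
Conditions: SmI2 (2.6 equiv, 0.1 M in THF), aminodiol 13 (2.8 equiv, recovered; enantiomer selected for the (2R,3S) product), MeOH (20 equiv), THF, −78 °C; 10 added by syringe pump (final 5 mM), then to −40 °C; air, aq. potassium sodium tartrate/NaHCO3
Reagents that add atoms: none
Why: Proposed new method: SmI2 carrying aminodiol 13 gives one electron to the aryl aldehyde, the most easily reduced group of 10, and the nucleophilic carbon of ketyl 14 (future C3) attacks the electron-poor acrylate β-carbon (future C2); a second electron converts the adduct radical into the trivalent samarium enolate 15, which metal-bound MeOH protonates at low temperature before the C2–O1 bond can break. The closest known reaction types are the ligand-free SmI2/MeOH cyclisation of aldehydes onto β-alkoxyacrylates, which gives 2,3-trans cyclic ethers, and the aminodiol-controlled enantioselective 5-exo cyclisation of keto ester ketyls; what is new is ligand control over an aryl aldehyde ketyl tethered through a phenol oxygen. The dihydrofuran ring (O1, C2, C3, C3a, C7a) closes in the 5-exo-trig mode, the 6-endo alternative being mismatched with the polarisation of the acrylate. The relative configuration comes from the (E)-alkene and from the bulky samarium alkoxide on C3 pointing away from the CHCO2Me terminus on C2, which gives trans; the absolute configuration at C3 (S), and through the trans rule at C2 (R), comes from the ligand shielding one face of the planar ketyl, C1′ being too far away to matter. The step needs cyclisation to win over pinacol coupling, over plain reduction to the benzylic alcohol and over aryloxide loss: the rigid ortho tether holds C2 next to C3, slow addition at high dilution keeps the ketyl concentration low, and MeOH is too weak an acid for the ketyl but quick enough for the enolate. The side-chain C–OSi bond sits meta to the ketyl carbon and is therefore not expelled, and with the hydroxyl and the ester arm on opposite faces no lactone can form.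

Step 8
Reactants: 16 methyl 2-[(2R,3S)-5-[(1R)-1-(tert-butyldimethylsilyloxy)ethyl]-3-hydroxy-2,3-dihydro-1-benzofuran-2-yl]acetate
Product: 18 2-[(2R,3S)-5-[(1R)-1-(tert-butyldimethylsilyloxy)ethyl]-3-hydroxy-2,3-dihydro-1-benzofuran-2-yl]acetaldehyde, via aluminium hemiacetal 17 (not isolated)
Conditions: i-Bu2AlH (2.2 equiv), CH2Cl2, −78 °C; MeOH at −78 °C, then aq. potassium sodium tartrate
Reagents that add atoms: none
Why: In this partial ester reduction the first equivalent of i-Bu2AlH is spent on the C3 hydroxyl and the second gives hemiacetal 17, which persists at −78 °C until the quench; the trans C3 alkoxide cannot reach the arm, so neither lactone nor lactol forms and no stereocentre is touched.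

Step 9
Reactants: 18 2-[(2R,3S)-5-[(1R)-1-(tert-butyldimethylsilyloxy)ethyl]-3-hydroxy-2,3-dihydro-1-benzofuran-2-yl]acetaldehyde; 6 formaldehyde (37 % aqueous solution)
Product: 19 2-[(2R,3S)-5-[(1R)-1-(tert-butyldimethylsilyloxy)ethyl]-3-hydroxy-2,3-dihydro-1-benzofuran-2-yl]prop-2-enal
Conditions: aq. CH2O (1.2 equiv), pyrrolidine (10 mol %), EtCO2H (10 mol %), i-PrOH, rt to 45 °C
Reagents that add atoms: formaldehyde 6, C=O
Why: The amine-catalysed α-methylenation of aldehydes (enamine Mannich reaction with formaldehyde, then loss of the amine) runs in a weakly acidic buffer that should keep the aryloxide on C2, and the product has no α-hydrogen left, so it can no longer open.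

Step 10
Reactants: 19 2-[(2R,3S)-5-[(1R)-1-(tert-butyldimethylsilyloxy)ethyl]-3-hydroxy-2,3-dihydro-1-benzofuran-2-yl]prop-2-enal
Product: 20 2-[(2R,3S)-3-hydroxy-5-[(1R)-1-hydroxyethyl]-2,3-dihydro-1-benzofuran-2-yl]prop-2-enal
Conditions: Bu4NF (1.5 equiv), AcOH (1.5 equiv), THF, 0 °C to rt
Reagents that add atoms: none
Why: Fluoride desilylation buffered with acetic acid is close to neutral, which spares the enal and avoids both ionisation at the two alkoxy-activated benzylic carbinols (C3, C1′) and dehydration to the benzofuran.

Step 11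
Reactants: 20 2-[(2R,3S)-3-hydroxy-5-[(1R)-1-hydroxyethyl]-2,3-dihydro-1-benzofuran-2-yl]prop-2-enal; 21 isovaleryl chloride
Product: 22 (1R)-1-[(2R,3S)-2-(1-formylvinyl)-3-(3-methylbutanoyloxy)-2,3-dihydro-1-benzofuran-5-yl]ethyl 3-methylbutanoate (CNP0316116.2)
Conditions: isovaleryl chloride (3 equiv), pyridine (6 equiv), 4-dimethylaminopyridine (10 mol %), CH2Cl2, 0 °C
Reagents that add atoms: isovaleryl chloride 21, CC(C)CC(Cl)=O
Why: Nucleophilic-catalysed acylation esterifies both secondary hydroxyls without touching their C–O bonds (retention at C3 and C1′), and pyridine takes up HCl, so neither benzylic chloride formation nor elimination to the benzofuran is expected at 0 °C.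

Compound list
1 | 4-hydroxyacetophenone | CC(=O)c1ccc(O)cc1 | starting material
2 | 4-(tert-butyldimethylsilyloxy)acetophenone | CC(=O)c1ccc(O[Si](C)(C)C(C)(C)C)cc1 | intermediate
3 | (1R)-1-[4-(tert-butyldimethylsilyloxy)phenyl]ethanol | CC(C)(C)[Si](C)(C)Oc1ccc([C@@H](C)O)cc1 | intermediate
4 | tert-butyl-[4-[(1R)-1-(tert-butyldimethylsilyloxy)ethyl]phenoxy]dimethylsilane (bis-silyl ether) | CC(C)(C)[Si](C)(C)Oc1ccc([C@@H](C)O[Si](C)(C)C(C)(C)C)cc1 | intermediate
5 | 4-[(1R)-1-(tert-butyldimethylsilyloxy)ethyl]phenol | Oc1ccc([C@@H](C)O[Si](C)(C)C(C)(C)C)cc1 | intermediate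
6 | formaldehyde (paraformaldehyde in step 4, 37 % aqueous solution in step 9) | C=O | starting material
7 | 4-[(1R)-1-(tert-butyldimethylsilyloxy)ethyl]-2-(hydroxymethyl)phenol (present as its magnesium salt) | OCc1cc([C@@H](C)O[Si](C)(C)C(C)(C)C)ccc1O | intermediate
8 | 5-[(1R)-1-(tert-butyldimethylsilyloxy)ethyl]-2-hydroxybenzaldehyde | O=Cc1cc([C@@H](C)O[Si](C)(C)C(C)(C)C)ccc1O | intermediate
9 | methyl propiolate | C#CC(=O)OC | starting material
10 | methyl (E)-3-[2-formyl-4-[(1R)-1-(tert-butyldimethylsilyloxy)ethyl]phenoxy]acrylate | COC(=O)/C=C/Oc1ccc([C@@H](C)O[Si](C)(C)C(C)(C)C)cc1C=O | intermediate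
11 | benzylamine | NCc1ccccc1 | starting material
12 | styrene oxide (one enantiomer) | C1OC1c1ccccc1 | starting material
13 | 2,2′-(benzylazanediyl)bis(1-phenylethanol) (C2-symmetric, one enantiomer; the SMILES omit the configurations of 12 and 13) | OC(CN(Cc1ccccc1)CC(O)c1ccccc1)c1ccccc1 | intermediate
14 | trivalent samarium ketyl of 10 (drawn without the aminodiol) | COC(=O)/C=C/Oc1ccc([C@@H](C)O[Si](C)(C)C(C)(C)C)cc1[CH]O[Sm]([I])[I] | intermediate
15 | trivalent samarium ester enolate of the cyclised (2R,3S) samarium alkoxide (drawn without the aminodiol) | COC(O[Sm]([I])[I])=C[C@H]1Oc2ccc([C@@H](C)O[Si](C)(C)C(C)(C)C)cc2[C@@H]1O[Sm]([I])[I] | intermediate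
16 | methyl 2-[(2R,3S)-5-[(1R)-1-(tert-butyldimethylsilyloxy)ethyl]-3-hydroxy-2,3-dihydro-1-benzofuran-2-yl]acetate | COC(=O)C[C@H]1Oc2ccc([C@@H](C)O[Si](C)(C)C(C)(C)C)cc2[C@@H]1O | intermediate
17 | bis(diisobutylaluminium) derivative of the methyl hemiacetal of 18 | COC(C[C@H]1Oc2ccc([C@@H](C)O[Si](C)(C)C(C)(C)C)cc2[C@@H]1O[Al](CC(C)C)CC(C)C)O[Al](CC(C)C)CC(C)C | intermediate
18 | 2-[(2R,3S)-5-[(1R)-1-(tert-butyldimethylsilyloxy)ethyl]-3-hydroxy-2,3-dihydro-1-benzofuran-2-yl]acetaldehyde | O=CC[C@H]1Oc2ccc([C@@H](C)O[Si](C)(C)C(C)(C)C)cc2[C@@H]1O | intermediate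
19 | 2-[(2R,3S)-5-[(1R)-1-(tert-butyldimethylsilyloxy)ethyl]-3-hydroxy-2,3-dihydro-1-benzofuran-2-yl]prop-2-enal | C=C(C=O)[C@H]1Oc2ccc([C@@H](C)O[Si](C)(C)C(C)(C)C)cc2[C@@H]1O | intermediate
20 | 2-[(2R,3S)-3-hydroxy-5-[(1R)-1-hydroxyethyl]-2,3-dihydro-1-benzofuran-2-yl]prop-2-enal | C=C(C=O)[C@H]1Oc2ccc([C@@H](C)O)cc2[C@@H]1O | intermediate
21 | isovaleryl chloride | CC(C)CC(Cl)=O | starting material
22 | (1R)-1-[(2R,3S)-2-(1-formylvinyl)-3-(3-methylbutanoyloxy)-2,3-dihydro-1-benzofuran-5-yl]ethyl 3-methylbutanoate | C=C(C=O)[C@H]1Oc2ccc([C@@H](C)OC(=O)CC(C)C)cc2[C@@H]1OC(=O)CC(C)C | target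

Total step count: 11 (ten on the main line plus the one-step ligand preparation).
Longest linear sequence: 10 steps (steps 1–5 and 7–11).

Steps most likely to fail

Step 7. The ligand may discriminate poorly between the two faces of the ketyl. Pinacol dimerisation, plain reduction of the aldehyde, or loss of the aryloxide before protonation may also take material. The fallback gives up induction and separates diastereomers, which is possible because C1′ is already fixed. From 10, the ligand-free SmI2/MeOH/THF cyclisation at −78 °C, the established aldehyde/β-alkoxyacrylate protocol, should give 16 together with the (2S,3R,1′R)-hydroxy ester F1. Acylation of the mixture with (1S,4R)-camphanic chloride (pyridine, 4-dimethylaminopyridine, CH2Cl2) gives the (2R,3S)-camphanate F2 and the (2S,3R)-camphanate F3, which are separated by crystallisation or chromatography. K2CO3 in MeOH at 0 °C cleaves F2 and comes back to the route at 16.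

Step 9. The enamine of 18 may expel the aryloxide O1 (E1cB), which opens the dihydrofuran ring and erodes C2. The fallback replaces the catalytic secondary-amine equilibrium by a stoichiometric Mannich, quaternisation and Hofmann-type elimination sequence. From 18, dimethylmethyleneammonium iodide (Me2N=CH2 iodide) and Et3N in CH2Cl2 give the Mannich base F4, and MeI converts it into the trimethylammonium iodide F5. In this salt nitrogen is by far the better nucleofuge than the aryloxide. Aqueous NaHCO3/CH2Cl2 then eliminates and comes back to the route at 19.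

Step 8. The reduction may run on to the primary alcohol, or the β-aryloxy aldehyde may open during work-up. The fallback reduces fully and re-oxidises. From 16, LiBH4 in THF/MeOH gives the primary/secondary diol F6. TEMPO (2,2,6,6-tetramethylpiperidine N-oxyl, catalytic) with PhI(OAc)2 in CH2Cl2 oxidises the primary alcohol in preference to the hindered C3 carbinol. The trans arrangement blocks lactol and lactone formation, and the sequence comes back to the route at 18.

Further compounds
F1 | step 7 | methyl 2-[(2S,3R)-5-[(1R)-1-(tert-butyldimethylsilyloxy)ethyl]-3-hydroxy-2,3-dihydro-1-benzofuran-2-yl]acetate | COC(=O)C[C@@H]1Oc2ccc([C@@H](C)O[Si](C)(C)C(C)(C)C)cc2[C@H]1O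
F2 | step 7 | (1S,4R)-camphanate of 16 at the C3 oxygen, ring centres (2R,3S) | CC1(C)[C@@]2(C)CC[C@]1(C(=O)O[C@H]3c4cc([C@@H](C)O[Si](C)(C)C(C)(C)C)ccc4O[C@@H]3CC(=O)OC)OC2=O
F3 | step 7 | (1S,4R)-camphanate of F1 at the C3 oxygen, ring centres (2S,3R) | CC1(C)[C@@]2(C)CC[C@]1(C(=O)O[C@@H]3c4cc([C@@H](C)O[Si](C)(C)C(C)(C)C)ccc4O[C@H]3CC(=O)OC)OC2=O
F4 | step 9 | 3-(dimethylamino)-2-[(2R,3S)-5-[(1R)-1-(tert-butyldimethylsilyloxy)ethyl]-3-hydroxy-2,3-dihydro-1-benzofuran-2-yl]propanal (α-carbon undefined) | CN(C)CC(C=O)[C@H]1Oc2ccc([C@@H](C)O[Si](C)(C)C(C)(C)C)cc2[C@@H]1O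
F5 | step 9 | trimethylammonium iodide derived from F4 | C[N+](C)(C)CC(C=O)[C@H]1Oc2ccc([C@@H](C)O[Si](C)(C)C(C)(C)C)cc2[C@@H]1O.[I-]
F6 | step 8 | (2R,3S)-5-[(1R)-1-(tert-butyldimethylsilyloxy)ethyl]-2-(2-hydroxyethyl)-2,3-dihydro-1-benzofuran-3-ol | OCC[C@H]1Oc2ccc([C@@H](C)O[Si](C)(C)C(C)(C)C)cc2[C@@H]1O
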